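Assumption: the target is read as (−)-epicatechin-3-O-gallate-(4β→8)-(−)-epigallocatechin-3-O-gallate, upper unit (2R,3R,4R), lower unit (2R,3R). Compounds 1, 2, 5, 7, 9 and 10 are taken as commercial.

**Retrosynthetic overview**
1. Target 16 ⇐ global O-debenzylation of the pentadeca-O-benzyl dimer 15.
2. 15 ⇐ C3–O ester bond made with inversion (Mitsunobu) from the 2,3-trans-3,4-cis alcohol 14 and tri-O-benzylgallic acid 7; 14 ⇐ hydride reduction of the 4-aryl-flavan-3-one 13.
3. Key C4–C8 bond of 13: C4 of flavan-3-one 4 is used as an enolonium (umpoled enolate on trivalent iodine) and is attacked by C8 of octa-O-benzyl-EGCG 8, so two natively nucleophilic carbons are joined.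
4. 4 ⇐ (+)-catechin (benzylation, oxidation); 8 ⇐ (−)-epigallocatechin (benzylation of the five phenols, then Steglich galloylation of the 3-OH with 7).
5. Ring order: no ring is built; both benzopyran units come intact from catechin and epigallocatechin, and only the interflavan bond, the upper C3 centre and the two gallate esters are made.

**Route**

Step 1
Reactants: 1 (+)-catechin; 2 benzyl bromide
Product: 3 5,7,3',4'-tetra-O-benzyl-(+)-catechin, (2R,3S)
Conditions: BnBr (4.4 equiv), K2CO3 (5 equiv), DMF, 0 °C → rt, Ar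
Reagents that add atoms: benzyl bromide 2, BrCc1ccccc1
Why: Williamson etherification; carbonate deprotonates only the four phenols, so the secondary 3-OH stays free and no stereocentre is touched.

Step 2
Reactants: 3 5,7,3',4'-tetra-O-benzyl-(+)-catechin
Product: 4 (2R)-5,7-bis(benzyloxy)-2-[3,4-bis(benzyloxy)phenyl]chroman-3-one
Conditions: Dess–Martin periodinane (1.5 equiv), wet CH2Cl2, rt
Reagents that add atoms: none
Why: Dess–Martin oxidation of the secondary alcohol under neutral conditions, which leaves the benzylic, α-oxygenated C2 centre (2R) intact.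

Step 3
Reactants: 5 (−)-epigallocatechin; 2 benzyl bromide
Product: 6 5,7,3',4',5'-penta-O-benzyl-(−)-epigallocatechin, (2R,3R)
Conditions: BnBr (5.5 equiv), K2CO3 (6 equiv), degassed DMF, 0 °C → rt, Ar
Reagents that add atoms: benzyl bromide 2, BrCc1ccccc1
Why: Williamson etherification of the five phenols only (the secondary 3-OH is not deprotonated by carbonate); cold, oxygen-free conditions protect the pyrogallol ring B from oxidation and C2 from base-induced epimerisation.

Step 4
Reactants: 6 penta-O-benzyl-(−)-epigallocatechin; 7 3,4,5-tris(benzyloxy)benzoic acid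
Product: 8 octa-O-benzyl-EGCG, (2R,3R)
Conditions: 7 (1.5 equiv), DCC (1.6 equiv), DMAP (0.3 equiv), CH2Cl2, 0 °C → rt
Reagents that add atoms: 3,4,5-tris(benzyloxy)benzoic acid 7, OC(=O)c1cc(OCc2ccccc2)c(OCc2ccccc2)c(OCc2ccccc2)c1
Why: Steglich esterification; the DCC-activated acid is passed on by DMAP to the axial 3-OH, the C3–O bond is never broken, so the ester forms with retention and (2R,3R) is kept.

Step 5
Reactants: 4 (2R)-tetra-O-benzylflavan-3-one; 9 trimethylsilyl triflate; 10 [hydroxy(tosyloxy)iodo]benzene (Koser's reagent); 8 octa-O-benzyl-EGCG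
Product: 13 (2R,4R)-5,7-bis(benzyloxy)-2-[3,4-bis(benzyloxy)phenyl]-4-(octa-O-benzyl-EGCG-8-yl)chroman-3-one (2,4-trans), via TMS enol ether 11 (not isolated), via enolonium species 12 (not isolated)
Conditions: TMSOTf (1.1 equiv), iPr2NEt (1.2 equiv), CH2Cl2, 0 °C; cannulate into PhI(OH)OTs (1.05 equiv)/BF3·OEt2 (1.5 equiv), CH2Cl2, −78 °C, 10 min; then 8 (3 equiv, excess recovered), −78 → −40 °C; aq. NaHCO3
Reagents that add atoms: octa-O-benzyl-EGCG 8, O=C(O[C@@H]1Cc2c(OCc3ccccc3)cc(OCc3ccccc3)cc2O[C@@H]1c1cc(OCc2ccccc2)c(OCc2ccccc2)c(OCc2ccccc2)c1)c1cc(OCc2ccccc2)c(OCc2ccccc2)c(OCc2ccccc2)c1; trimethylsilyl triflate 9, C[Si](C)(C)OS(=O)(=O)C(F)(F)F (its silicon stays only in 11); [hydroxy(tosyloxy)iodo]benzene 10, Cc1ccc(cc1)S(=O)(=O)OI(O)c1ccccc1 (its iodine and tosylate stay only in 12)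
Why: Proposed new method: soft enolisation goes to the less hindered benzylic C4H2 side (ring-A-conjugated 2H-chromene 11, C2 untouched), PhI(OH)OTs/BF3 turns 11 into the λ3-iodanyl enolate 12 whose C4 is now electrophilic (an α-keto benzylic cation equivalent stabilised by the 5,7-dialkoxy ring A), and C8 of 8 (the most nucleophilic and less hindered ring-A position) attacks it in a Friedel–Crafts sense with loss of PhI, anti to the C2 aryl so that the new aryl sits pseudo-axial and 2,4-trans (also the expected thermodynamic epimer at this enolisable centre, since the pseudo-axial aryl avoids the 5-benzyloxy group); closest known reaction type: α-arylation of ketones by indoles and pyrroles via enolonium species made from silyl enol ethers and Koser's reagent/BF3.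

Step 6
Reactants: 13 (2R,4R)-4-aryl-flavan-3-one
Product: 14 5,7,3',4'-tetra-O-benzylcatechin-(4β→8)-octa-O-benzyl-EGCG, upper unit (2R,3S,4R), 2,3-trans-3,4-cis
Conditions: NaBH4, CeCl3·7H2O, THF/MeOH, −78 → −40 °C
Reagents that add atoms: none
Why: Luche-type hydride reduction in which hydride adds axially to C3, anti to the pseudo-axial C4 aryl (Felkin–Anh), giving the equatorial 3S alcohol cis to the C4 aryl and trans to the C2 aryl, while CeCl3 suppresses enolisation at C4 and the cold borohydride leaves the gallate ester alone.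

Step 7
Reactants: 14 2,3-trans-3,4-cis alcohol; 7 3,4,5-tris(benzyloxy)benzoic acid
Product: 15 pentadeca-O-benzyl-epicatechin-3-O-gallate-(4β→8)-epigallocatechin-3-O-gallate, upper unit (2R,3R,4R)
Conditions: 7 (3 equiv), PPh3 (3 equiv), DIAD (3 equiv), toluene, 0 → 40 °C
Reagents that add atoms: 3,4,5-tris(benzyloxy)benzoic acid 7, OC(=O)c1cc(OCc2ccccc2)c(OCc2ccccc2)c(OCc2ccccc2)c1
Why: Mitsunobu esterification installs the gallate and inverts C3 (3S → 3R) in one SN2 event, giving the natural 2,3-cis-3,4-trans array; the backside path runs over O1 and C4a, which carry no axial groups, and the equatorial leaving group has no antiperiplanar hydrogen for E2.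

Step 8
Reactants: 15 pentadeca-O-benzyl dimer
Product: 16 epicatechin-3-O-gallate-(4β→8)-epigallocatechin-3-O-gallate (target, CNP0296769.1)
Conditions: H2 (1 atm), Pd(OH)2/C, THF/MeOH/H2O, rt; filter under Ar, lyophilise
Reagents that add atoms: none
Why: Catalytic hydrogenolysis cleaves all fifteen benzyl ethers under neutral conditions, leaving both gallate esters, the acid-labile interflavan bond and every stereocentre untouched.

Origin of the stereocentres: upper C2 comes from (+)-catechin, upper C4 is set in step 5, upper C3 is set in step 6 and inverted in step 7, and lower C2/C3 come from (−)-epigallocatechin.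

**Compound list**
1 | (+)-catechin, (2R,3S) | O[C@H]1Cc2c(O)cc(O)cc2O[C@@H]1c1ccc(O)c(O)c1 | starting material
2 | benzyl bromide | BrCc1ccccc1 | starting material
3 | 5,7,3',4'-tetra-O-benzyl-(+)-catechin, (2R,3S) | O[C@H]1Cc2c(OCc3ccccc3)cc(OCc3ccccc3)cc2O[C@@H]1c1ccc(OCc2ccccc2)c(OCc2ccccc2)c1 | intermediate
4 | (2R)-5,7-bis(benzyloxy)-2-[3,4-bis(benzyloxy)phenyl]chroman-3-one | O=C1Cc2c(OCc3ccccc3)cc(OCc3ccccc3)cc2O[C@@H]1c1ccc(OCc2ccccc2)c(OCc2ccccc2)c1 | intermediate
5 | (−)-epigallocatechin, (2R,3R) | O[C@@H]1Cc2c(O)cc(O)cc2O[C@@H]1c1cc(O)c(O)c(O)c1 | starting material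
6 | 5,7,3',4',5'-penta-O-benzyl-(−)-epigallocatechin, (2R,3R), free 3-OH | O[C@@H]1Cc2c(OCc3ccccc3)cc(OCc3ccccc3)cc2O[C@@H]1c1cc(OCc2ccccc2)c(OCc2ccccc2)c(OCc2ccccc2)c1 | intermediate
7 | 3,4,5-tris(benzyloxy)benzoic acid | OC(=O)c1cc(OCc2ccccc2)c(OCc2ccccc2)c(OCc2ccccc2)c1 | starting material
8 | octa-O-benzyl-EGCG, (2R,3R) | O=C(O[C@@H]1Cc2c(OCc3ccccc3)cc(OCc3ccccc3)cc2O[C@@H]1c1cc(OCc2ccccc2)c(OCc2ccccc2)c(OCc2ccccc2)c1)c1cc(OCc2ccccc2)c(OCc2ccccc2)c(OCc2ccccc2)c1 | intermediate
9 | trimethylsilyl trifluoromethanesulfonate | C[Si](C)(C)OS(=O)(=O)C(F)(F)F | starting material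
10 | [hydroxy(tosyloxy)iodo]benzene (Koser's reagent) | Cc1ccc(cc1)S(=O)(=O)OI(O)c1ccccc1 | starting material
11 | (2R)-5,7-bis(benzyloxy)-2-[3,4-bis(benzyloxy)phenyl]-3-(trimethylsilyloxy)-2H-chromene (TMS enol ether of 4) | C[Si](C)(C)OC1=Cc2c(OCc3ccccc3)cc(OCc3ccccc3)cc2O[C@@H]1c1ccc(OCc2ccccc2)c(OCc2ccccc2)c1 | intermediate
12 | enolonium species: (2R)-3-{[phenyl(tosyloxy)-λ3-iodanyl]oxy}-2H-chromene analogue of 11, drawn as the O-bound trivalent-iodine enolate | Cc1ccc(cc1)S(=O)(=O)OI(c1ccccc1)OC1=Cc2c(OCc3ccccc3)cc(OCc3ccccc3)cc2O[C@@H]1c1ccc(OCc2ccccc2)c(OCc2ccccc2)c1 | intermediate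
13 | (2R,4R)-5,7-bis(benzyloxy)-2-[3,4-bis(benzyloxy)phenyl]-4-(octa-O-benzyl-EGCG-8-yl)chroman-3-one, 2,4-trans | O=C1[C@@H](c2c(OCc3ccccc3)cc(OCc3ccccc3)c3c2O[C@H](c2cc(OCc4ccccc4)c(OCc4ccccc4)c(OCc4ccccc4)c2)[C@H](OC(=O)c2cc(OCc4ccccc4)c(OCc4ccccc4)c(OCc4ccccc4)c2)C3)c2c(OCc3ccccc3)cc(OCc3ccccc3)cc2O[C@@H]1c1ccc(OCc2ccccc2)c(OCc2ccccc2)c1 | intermediate
14 | 5,7,3',4'-tetra-O-benzylcatechin-(4β→8)-octa-O-benzyl-EGCG, upper unit (2R,3S,4R), free 3-OH | O[C@H]1[C@@H](c2c(OCc3ccccc3)cc(OCc3ccccc3)c3c2O[C@H](c2cc(OCc4ccccc4)c(OCc4ccccc4)c(OCc4ccccc4)c2)[C@H](OC(=O)c2cc(OCc4ccccc4)c(OCc4ccccc4)c(OCc4ccccc4)c2)C3)c2c(OCc3ccccc3)cc(OCc3ccccc3)cc2O[C@@H]1c1ccc(OCc2ccccc2)c(OCc2ccccc2)c1 | intermediate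
15 | pentadeca-O-benzyl-epicatechin-3-O-gallate-(4β→8)-epigallocatechin-3-O-gallate, upper unit (2R,3R,4R) | O=C(O[C@@H]1[C@@H](c2c(OCc3ccccc3)cc(OCc3ccccc3)c3c2O[C@H](c2cc(OCc4ccccc4)c(OCc4ccccc4)c(OCc4ccccc4)c2)[C@H](OC(=O)c2cc(OCc4ccccc4)c(OCc4ccccc4)c(OCc4ccccc4)c2)C3)c2c(OCc3ccccc3)cc(OCc3ccccc3)cc2O[C@@H]1c1ccc(OCc2ccccc2)c(OCc2ccccc2)c1)c1cc(OCc2ccccc2)c(OCc2ccccc2)c(OCc2ccccc2)c1 | intermediate
16 | epicatechin-3-O-gallate-(4β→8)-epigallocatechin-3-O-gallate (CNP0296769.1) | O=C(O[C@@H]1[C@@H](c2c(O)cc(O)c3c2O[C@H](c2cc(O)c(O)c(O)c2)[C@H](OC(=O)c2cc(O)c(O)c(O)c2)C3)c2c(O)cc(O)cc2O[C@@H]1c1ccc(O)c(O)c1)c1cc(O)c(O)c(O)c1 | target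

**Step count**
Total: 8 steps. Longest linear sequence: 6 steps (1, 2, 5, 6, 7, 8; the branch 3, 4, 5, 6, 7, 8 is equally long).

**Three steps most likely to fail**

Step 5 (enolonium arylation). Enolisation of 4 toward C2 instead of C4 would erase the C2 centre. The cationic intermediate can also lose H-2 and aromatise to the 3-hydroxyflavylium ion (tetra-O-benzylcyanidin). Trivalent iodine can attack the trialkoxyarenes, and C6-arylation or self-arylation of 4 can compete. The fallback swaps which partner is polarity-reversed and avoids a C4 cation altogether. It sets out from 8: NBS (1.0 equiv) in CH2Cl2 at −78 → 0 °C brominates the ring-A position next to the pyran oxygen and gives 8-bromo-octa-O-benzyl-EGCG F1. Ketone 4 is then α-arylated with F1 under palladium catalysis (Pd2(dba)3 as a zerovalent palladium source, XPhos, K3PO4, toluene, 80 °C). Here the C4 enolate reacts in its native sense with an aryl–palladium electrophile, and the product equilibrates to the 2,4-trans epimer. The fallback comes back to the route at 13. Its own risk is slow base-induced epimerisation at C2.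

Step 6 (reduction). Ketone 13 is strongly enolisable at C4, so partial C4 epimerisation before or during reduction would give the all-cis alcohol as a by-product. The fallback uses that lability instead of fighting it. It sets out from 13 and runs a Noyori asymmetric transfer hydrogenation under dynamic kinetic resolution: RuCl[(S,S)-TsDPEN](p-cymene) or its (R,R) enantiomer, HCO2H/Et3N 5:2, CH2Cl2, rt. Both catalyst enantiomers are tried and the one that gives the 3S carbinol is kept. C4 epimerises through the enol faster than hydride transfer, and the cis-selective, catalyst-controlled reduction funnels both C4 epimers to the 3,4-cis alcohol. It comes back to the route at 14. No new compound is made on this way (none F0).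

Step 7 (Mitsunobu inversion). The carbinol is flanked by two aryl-bearing carbons; possible failures are no reaction, retention via an acyloxyphosphonium, elimination, or ring-A/ring-oxygen participation. The fallback separates activation from displacement. It sets out from 14: Tf2O and pyridine in CH2Cl2 at −40 °C give the 3-O-triflate of 14 F2. This is displaced in an SN2 reaction by cesium 3,4,5-tris(benzyloxy)benzoate (from 7 and Cs2CO3) with 18-crown-6 in toluene at 0 °C → rt, with inversion at C3. It comes back to the route at 15.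

**Further compounds**
F1 | step 5 | 8-bromo-octa-O-benzyl-EGCG, (2R,3R) | O=C(O[C@@H]1Cc2c(OCc3ccccc3)cc(OCc3ccccc3)c(Br)c2O[C@@H]1c1cc(OCc2ccccc2)c(OCc2ccccc2)c(OCc2ccccc2)c1)c1cc(OCc2ccccc2)c(OCc2ccccc2)c(OCc2ccccc2)c1
F0 | step 6 | none | none
F2 | step 7 | 3-O-trifluoromethanesulfonate of 14, upper unit (2R,3S,4R) | O=S(=O)(O[C@H]1[C@@H](c2c(OCc3ccccc3)cc(OCc3ccccc3)c3c2O[C@H](c2cc(OCc4ccccc4)c(OCc4ccccc4)c(OCc4ccccc4)c2)[C@H](OC(=O)c2cc(OCc4ccccc4)c(OCc4ccccc4)c(OCc4ccccc4)c2)C3)c2c(OCc3ccccc3)cc(OCc3ccccc3)cc2O[C@@H]1c1ccc(OCc2ccccc2)c(OCc2ccccc2)c1)C(F)(F)F
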